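A one-step world was where the meeting began: the chair proposed that substrate and coupling partner go mole for mole, at rate k[substrate][partner].

in all of them: substrate 0.48 M; free catalyst 4.8 mM

| run | coupling partner | remark | time |
|---|---|---|---|
| Monday's | 0.61 M | run made earlier |  |
| Friday's | 0.74 M | run made earlier |  |
| Wednesday's | 1.2 M | run made earlier |  |
| north | 0.530 M |  | 5.0 d |
| south-east | 1.10 M |  | 5.0 d |

- Monday's (time / d: product / %, catalyst intermediate B / %, substrate / %): 0.500: 12.3, 0, 88.4; 1.04: 18.7, 0.4, 81.2; 1.67: 24.6, 0, 75.0; 2.08: 29.7, 0.2, 70.8; 2.50: 33.6, 0.3, 66.4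
- Friday's (time / d: product / %, catalyst intermediate B / %, substrate / %): 0.500: 14.3, 0, 85.9; 1.04: 22.8, 0, 77.0; 1.67: 29.3, 0, 70.1; 2.08: 34.2, 0, 65.3; 2.50: 38.6, 0, 61.1
- Wednesday's (time / d: product / %, catalyst intermediate B / %, substrate / %): 0.208: 13.5, 0.6, 86.0; 0.625: 26.5, 0, 74.0; 1.25: 38.4, 0, 61.5; 1.67: 45.3, 0, 55.2; 2.50: 55.7, 0, 45.5

(each reading ± 0.5 percentage points)

* which of these there is most of at the end, counted by the substrate in it, north (catalyst intermediate B / substrate / product)
* which of these there is most of at the end, counted by the substrate in it, south-east (catalyst intermediate B / substrate / product)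
* how much there is at the end of the one of these that leads, in percent of the substrate charged: north
* how much there is at the end of the one of these that leads, in percent of the substrate charged: south-east

The analyst then put the runs to that test. With a and b the charges of substrate and coupling partner, and s the fraction of substrate left, she plotted G = ln[(b − a + a·s)/(b·s)]/(b − a). In a one-step world G rises straight with time, at slope k.

Between the second and last readings, Monday's gave 0.286 L mol⁻¹ d⁻¹, Friday's 0.269 L mol⁻¹ d⁻¹ and Wednesday's 0.259 L mol⁻¹ d⁻¹. She froze their mean, 0.271 L mol⁻¹ d⁻¹, as the working constant k, the late slope of G against time.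

The sceptic objected that the lines miss the origin. The analyst agreed: the mean G at the last reading is 0.772 L mol⁻¹, more than k times that time. So she reckoned forward from there, which gives G = 1.45 L mol⁻¹ at 5.0 d.

Solving G for s, she left north 55.6 % substrate, and south-east 72.1 % product.

The forecast, tabled next, argued “Rate is therefore first order in each reactant”. It gave north substrate at 56 % and south-east product at 71 %, a little below the analyst on south-east.

The flasks give north substrate at 55.2 % and south-east product at 73.7 %.

    substrate + catalyst intermediate A ⇌ catalyst intermediate B (K = 1.20 L mol⁻¹, k = 35.0 L mol⁻¹ h⁻¹)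
    2 free catalyst ⇌ resting dimer (K = 15000 L mol⁻¹, k = 360 L mol⁻¹ h⁻¹)
    catalyst intermediate B → free catalyst + product (k = 44.0 h⁻¹)
    coupling partner + free catalyst ⇌ catalyst intermediate A (K = 1.80 L mol⁻¹, k = 56.0 L mol⁻¹ h⁻¹)

Carried to north, k gave 55.6 % against the flask's 55.2 %. In north at 5.00 d, resting dimer, the catalyst's resting state, holds 87.9 % of the catalyst. Suppose, as a working assumption, that k goes with the square root of the catalyst charge. For the neighbour flask, north with 0.0082 M of free catalyst, that reckoning puts k at 0.355 L mol⁻¹ d⁻¹. Scaling G by the same root, it puts substrate at 48.7 %. That neighbour flask holds 47.6 % substrate and, more than that, 52.4 % product.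

All runs are calculated from invented constants.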